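**Retrosynthetic overview**
1. Target 28 ⇐ primary alcohol 25 (oxidation, esterification) ⇐ mesylate 21. The 1,2-dioxane is closed last: O1–C6 by cobalt-mediated peroxidation of the C13 methylidene group, then O2–C3 by intramolecular peroxide displacement of the (3R)-mesylate with inversion.
2. C2 and C3 ⇐ Evans syn-aldol of aldehyde 15 with imide 16; dioxane C3–C5 ⇐ B-alkyl Suzuki coupling of acetal 12 with enol triflate 11 of methyl ketone 9.
3. Ketone 9 ⇐ ent-copalol 5 by cleavage of C13=C14 and shift of C8=C17 to C7=C8.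
4. The strategy rests on the trans-fused decalin (rings A and B, gem-dimethyl C4, C5/C9/C10 in the antipodal ent-labdane sense, C7=C8 alkene) and its C9 side chain C11–C12–C13(CH3), where C13 is dioxane C6. ent-Copalyl diphosphate synthase makes this unit from acyclic diphosphate 3 by forming C4–C5 and C9–C10.
5. Ring order: rings A and B together (step 3), then the dioxane ring (steps 15 and 16).

Key step: step 3

**Remarks**
- Labdane numbering (C1–C17) is used for the decalin and its side chain, and dioxane numbering (O1, O2, C3–C6) for the peroxide ring; dioxane C6 is labdane C13.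
- In names, Dx = (1R,4aR,8aR)-5,5,8a-trimethyl-2-methylidenedecahydronaphthalen-1-yl and Dn = (1R,4aR,8aR)-2,5,5,8a-tetramethyl-1,4,4a,5,6,7,8,8a-octahydronaphthalen-1-yl.
- Diphosphates 3 and 4 are drawn as free acids and handled as ammonium salts.
- Assumption on dioxane C6: it is a quaternary centre remote from every controlling element, so step 15 should form both epimers and the (6S) epimer is separated after ring closure in step 16.

**Route**

Step 1
Reactants: 1 (2E,6E,10E)-geranylgeraniol
Product: 2 (2E,6E,10E)-geranylgeranyl chloride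
Conditions: NCS, Me2S, CH2Cl2, −30 → 0 °C
Reagents that add atoms: N-chlorosuccinimide, O=C1CCC(=O)N1Cl
Why: Corey–Kim chlorination turns the primary allylic alcohol into the chloride by SN2 attack of chloride on the alkoxysulfonium ion, without allylic transposition or loss of the 2E geometry.

Step 2
Reactants: 2 (2E,6E,10E)-geranylgeranyl chloride
Product: 3 (2E,6E,10E)-geranylgeranyl diphosphate (isolated as its ammonium salt)
Conditions: (Bu4N)3HP2O7, MeCN, rt; then Dowex 50W-X8 (NH4+ form), cellulose chromatography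
Reagents that add atoms: tris(tetrabutylammonium) hydrogen diphosphate, CCCC[N+](CCCC)(CCCC)CCCC.CCCC[N+](CCCC)(CCCC)CCCC.CCCC[N+](CCCC)(CCCC)CCCC.OP(=O)([O-])OP(=O)([O-])[O-]
Why: SN2 displacement of the primary allylic chloride by the diphosphate anion in acetonitrile is the standard preparation of prenyl diphosphates and keeps the all-E geometry.

Step 3
Reactants: 3 (2E,6E,10E)-geranylgeranyl diphosphate
Product: 4 ent-copalyl diphosphate
Conditions: recombinant ent-copalyl diphosphate synthase (Arabidopsis thaliana, transit peptide removed, expressed in Escherichia coli), 50 mM HEPES pH 7.5, 0.1 mM MgCl2, 10% glycerol, 5 mM dithiothreitol, 30 °C, 3 fed in portions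
Reagents that add atoms: none
Why: The general acid of the enzyme (the middle aspartic acid of its DxDD motif) protonates the terminal alkene of 3 at the carbon that becomes C3; the C4 cation is captured by the next alkene to form C4–C5, the resulting C10 cation by the following alkene to form C9–C10, and the C8 cation loses a C17 proton to leave the exocyclic alkene, with the diphosphate untouched. This is the native reaction of ent-copalyl diphosphate synthase, a protonation-initiated (class 2) diterpene cyclase, and its chemical counterpart is a Brønsted-acid cation–olefin polyene bicyclisation. Ring A closes by 6-endo-trig attack of the alkene whose carbons become C5 and C10 on the C4 cation, and ring B by 6-endo-trig attack of the alkene whose carbons become C9 and C8 on the C10 cation, both as anti additions in a chair–chair fold. C5, C9 and C10 are set together: the trans ring fusion and the equatorial C9 side chain follow from the E alkenes and the chair–chair fold, and the absolute (5R,9R,10R) sense follows from the antipodal fold imposed by the active site. The step needs enantiofacial selection, a stop at the bicyclic stage and regioselective loss of a C17 proton, and all three are properties of the enzyme on its native substrate. Substrate inhibition is avoided by keeping MgCl2 near 0.1 mM and feeding 3 slowly.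

Step 4
Reactants: 4 ent-copalyl diphosphate
Product: 5 ent-copalol
Conditions: calf intestinal alkaline phosphatase, glycine–NaOH buffer pH 9, 1 mM MgCl2, 37 °C; hexane extraction
Reagents that add atoms: none
Why: Phosphatase-catalysed hydrolysis cleaves only P–O bonds, so the allylic C–O bond, the E geometry and the three stereocentres should be untouched.

Step 5
Reactants: 5 ent-copalol
Product: 6 13,14-epoxy-ent-labd-8(17)-en-15-ol (both epoxide diastereomers)
Conditions: VO(acac)2 (2 mol%), tBuOOH, CH2Cl2, 0 °C → rt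
Reagents that add atoms: tert-butyl hydroperoxide, CC(C)(C)OO
Why: Hydroxyl-directed vanadium-catalysed epoxidation delivers oxygen only to the allylic C13=C14 alkene and leaves the isolated C8=C17 alkene; the epoxide configuration is irrelevant because C14 is lost and C13 becomes a carbonyl carbon in step 6.

Step 6
Reactants: 6 13,14-epoxy-ent-labd-8(17)-en-15-ol
Product: 8 14,15-dinor-ent-labd-8(17)-en-13-one, via ent-labd-8(17)-ene-13,14,15-triol 7 (not isolated)
Conditions: H5IO6 (2.2 equiv), THF/H2O, 0 °C → rt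
Reagents that add atoms: water, O
Why: Periodic acid hydrolyses the epoxy alcohol to the 13,14,15-triol and cleaves both glycol C–C bonds (Malaprade cleavage), which leaves C13 as a methyl ketone.

Step 7
Reactants: 8 14,15-dinor-ent-labd-8(17)-en-13-one
Product: 9 14,15-dinor-ent-labd-7-en-13-one
Conditions: Co(salen)Cl [salen = N,N'-bis(3,5-di-tert-butylsalicylidene)-1,2-cyclohexanediamine dianion] (3 mol%), PhSiH3 (6 mol%), benzene, rt; chromatography on AgNO3-impregnated silica
Reagents that add atoms: none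
Why: Radical olefin isomerisation by metal-hydride hydrogen-atom transfer: a cobalt hydride delivers a hydrogen atom to C17 of the 1,1-disubstituted alkene, the cobalt metalloradical takes a hydrogen back from the more accessible C7 methylene of the tertiary C8 radical, and the trisubstituted C7=C8 product should no longer react; any C8=C9 isomer is removed on the silver-loaded silica.

Step 8
Reactants: 9 14,15-dinor-ent-labd-7-en-13-one
Product: 11 4-(Dn)but-1-en-2-yl trifluoromethanesulfonate, via potassium enolate 10 (not isolated)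
Conditions: KN(SiMe3)2, THF, −78 °C; PhNTf2, −78 → 0 °C
Reagents that add atoms: N-phenylbis(trifluoromethanesulfonimide), O=S(=O)(N(c1ccccc1)S(=O)(=O)C(F)(F)F)C(F)(F)F
Why: The bulky amide base removes a proton from the C16 methyl group under kinetic control and the terminal enolate is O-sulfonylated (regioselective enol triflate formation).

Step 9
Reactants: 11 4-(Dn)but-1-en-2-yl trifluoromethanesulfonate; 12 acrolein diethyl acetal
Product: 14 (1R,4aR,8aR)-1-(6,6-diethoxy-3-methylidenehexyl)-2,5,5,8a-tetramethyl-1,4,4a,5,6,7,8,8a-octahydronaphthalene, via 9-(3,3-diethoxypropyl)-9-borabicyclo[3.3.1]nonane 13 (not isolated)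
Conditions: 12, 9-BBN-H, THF, 0 °C → rt; then 11, Pd(dppf)Cl2 (5 mol%), 3 M aq. K3PO4, THF/DMF, 60 °C
Reagents that add atoms: none
Why: Anti-Markovnikov hydroboration of 12 followed by B-alkyl Suzuki–Miyaura coupling with the alkenyl triflate joins C13 to the three-carbon acetal chain and keeps C16 as the methylidene carbon.

Step 10
Reactants: 14 the diene diethyl acetal
Product: 15 4-methylidene-6-(Dn)hexanal
Conditions: 1 M HCl/THF (1:4), rt
Reagents that add atoms: water, O
Why: Acid-catalysed acetal hydrolysis with dilute aqueous acid at room temperature frees the aldehyde, and the two unactivated alkenes should not be protonated under these conditions.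

Step 11
Reactants: 15 4-methylidene-6-(Dn)hexanal; 16 (4S)-4-benzyl-3-propanoyl-1,3-oxazolidin-2-one
Product: 18 (4S)-4-benzyl-3-[(2S,3R)-3-hydroxy-2-methyl-6-methylidene-8-(Dn)octanoyl]-1,3-oxazolidin-2-one, via dibutylboron Z-enolate 17 (not isolated)
Conditions: 16, Bu2BOTf, iPr2NEt, CH2Cl2, 0 °C; 15, −78 → 0 °C; then pH 7 phosphate buffer, MeOH, 30% H2O2, 0 °C
Reagents that add atoms: none
Why: Evans syn-aldol: the Z-boron enolate adds to the aldehyde through a chair Zimmerman–Traxler transition state on the face away from the benzyl group, which sets C2 (S) and C3 (R) together.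

Step 12
Reactants: 18 the syn-aldol imide
Product: 19 (2R,3R)-2-methyl-6-methylidene-8-(Dn)octane-1,3-diol
Conditions: LiBH4, MeOH (1 equiv), THF, 0 °C
Reagents that add atoms: none
Why: Reductive cleavage of the auxiliary by LiBH4 gives the 1,3-diol, removes the acidic C2–H/carbonyl pair that would later allow β-elimination, and leaves C2 and C3 untouched (the C2 descriptor changes to R only by priority).

Step 13
Reactants: 19 the 1,3-diol
Product: 20 (2R,3R)-1-[(tert-butyldiphenylsilyl)oxy]-2-methyl-6-methylidene-8-(Dn)octan-3-ol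
Conditions: tBuPh2SiCl, imidazole, CH2Cl2, 0 °C
Reagents that add atoms: tert-butyl(chloro)diphenylsilane, CC(C)(C)[Si](Cl)(c1ccccc1)c1ccccc1
Why: Silyl ether formation with the bulky chlorosilane is selective for the primary hydroxyl over the hindered secondary one.

Step 14
Reactants: 20 the primary silyl ether
Product: 21 (2R,3R)-1-[(tert-butyldiphenylsilyl)oxy]-2-methyl-6-methylidene-8-(Dn)octan-3-yl methanesulfonate
Conditions: MsCl, Et3N, CH2Cl2, 0 °C
Reagents that add atoms: methanesulfonyl chloride, CS(=O)(=O)Cl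
Why: O-Sulfonylation of the secondary alcohol proceeds with retention at C3 and turns the (3R)-hydroxyl into a leaving group.

Step 15
Reactants: 21 the (3R)-mesylate
Product: 22 (2R,3R,6RS)-1-[(tert-butyldiphenylsilyl)oxy]-2,6-dimethyl-8-(Dn)-6-[(triethylsilyl)peroxy]octan-3-yl methanesulfonate
Conditions: Co(thd)2 (10 mol%; thd = 2,2,6,6-tetramethylheptane-3,5-dionate), O2 (1 atm), Et3SiH, 1,2-dichloroethane, rt
Reagents that add atoms: dioxygen, O=O; triethylsilane, CC[SiH](CC)CC
Why: Mukaiyama–Isayama peroxysilylation: cobalt-hydride hydrogen-atom transfer to C16 of the less hindered 1,1-disubstituted alkene, in preference to the ring C7=C8 alkene, gives the tertiary C13 radical, which is trapped by O2 from either face and silylated, so C13 (dioxane C6) should form as both epimers.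

Step 16
Reactants: 22 the triethylsilyl peroxide (both C6 epimers)
Product: 24 tert-butyl{(2R)-2-[(3S,6S)-6-methyl-6-(2-(Dn)ethyl)-1,2-dioxan-3-yl]propoxy}diphenylsilane, via tetrabutylammonium peroxide 23 (not isolated)
Conditions: Bu4NF (1.05 equiv), THF, −20 → 0 °C; chromatography to remove the (6R) epimer
Reagents that add atoms: none
Why: Fluoride cleaves the peroxy–silicon bond and the peroxide anion displaces the C3 mesylate in an intramolecular SN2 reaction (6-exo-tet), which inverts C3 to S and closes the 1,2-dioxane; the (3S,6S) and (3S,6R) diastereomers are separated at this stage.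

Step 17
Reactants: 24 the (3S,6S)-dioxane silyl ether
Product: 25 (2R)-2-[(3S,6S)-6-methyl-6-(2-(Dn)ethyl)-1,2-dioxan-3-yl]propan-1-ol
Conditions: HF·pyridine, pyridine, THF, 0 °C → rt
Reagents that add atoms: none
Why: Fluoride-mediated cleavage of the silyl ether under buffered, non-basic conditions frees the primary alcohol and avoids base that could trigger Kornblum–DeLaMare cleavage at C3.

Step 18
Reactants: 25 the dioxane alcohol
Product: 27 (2S)-2-[(3S,6S)-6-methyl-6-(2-(Dn)ethyl)-1,2-dioxan-3-yl]propanoic acid, via aldehyde 26 (not isolated)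
Conditions: TEMPO (20 mol%), PhI(OAc)2 (2.2 equiv), MeCN/H2O (1:1), rt
Reagents that add atoms: water, O
Why: Oxoammonium-mediated oxidation takes the primary alcohol through the aldehyde hydrate to the acid under near-neutral conditions, which should spare the peroxide, the C7=C8 alkene and the C2 stereocentre.

Step 19
Reactants: 27 the dioxane acid
Product: 28 methyl (2S)-2-[(3S,6S)-6-methyl-6-(2-(Dn)ethyl)-1,2-dioxan-3-yl]propanoate (CNP0124238.1)
Conditions: Me3SiCHN2, MeOH/toluene (1:4), 0 °C
Reagents that add atoms: (trimethylsilyl)diazomethane, C[Si](C)(C)C=[N+]=[N-]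
Why: Esterification with the diazomethane equivalent runs under neutral conditions, so neither C2 epimerisation nor β-elimination of the peroxide should occur.

**Compound list**
1 | (2E,6E,10E)-geranylgeraniol | CC(C)=CCC/C(C)=C/CC/C(C)=C/CC/C(C)=C/CO | starting material
2 | (2E,6E,10E)-geranylgeranyl chloride | CC(C)=CCC/C(C)=C/CC/C(C)=C/CC/C(C)=C/CCl | intermediate
3 | (2E,6E,10E)-geranylgeranyl diphosphate | CC(C)=CCC/C(C)=C/CC/C(C)=C/CC/C(C)=C/COP(=O)(O)OP(=O)(O)O | intermediate
4 | ent-copalyl diphosphate, (2E)-3-methyl-5-(Dx)pent-2-en-1-yl diphosphate | OP(=O)(O)OP(=O)(O)OC/C=C(\C)CC[C@@H]1C(=C)CC[C@@H]2C(C)(C)CCC[C@@]12C | intermediate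
5 | ent-copalol, (2E)-3-methyl-5-(Dx)pent-2-en-1-ol | OC/C=C(\C)CC[C@@H]1C(=C)CC[C@@H]2C(C)(C)CCC[C@@]12C | intermediate
6 | 13,14-epoxy-ent-labd-8(17)-en-15-ol, {3-methyl-3-[2-(Dx)ethyl]oxiran-2-yl}methanol, trans epoxide, both diastereomers | OCC1OC1(C)CC[C@@H]2C(=C)CC[C@@H]3C(C)(C)CCC[C@@]23C | intermediate
7 | ent-labd-8(17)-ene-13,14,15-triol, diastereomer mixture | OCC(O)C(C)(O)CC[C@@H]1C(=C)CC[C@@H]2C(C)(C)CCC[C@@]12C | intermediate
8 | 14,15-dinor-ent-labd-8(17)-en-13-one, 4-(Dx)butan-2-one | CC(=O)CC[C@@H]1C(=C)CC[C@@H]2C(C)(C)CCC[C@@]12C | intermediate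
9 | 14,15-dinor-ent-labd-7-en-13-one, 4-(Dn)butan-2-one | CC(=O)CC[C@@H]1C(C)=CC[C@@H]2C(C)(C)CCC[C@@]12C | intermediate
10 | potassium 4-(Dn)but-1-en-2-olate | [K+].[O-]C(=C)CC[C@@H]1C(C)=CC[C@@H]2C(C)(C)CCC[C@@]12C | intermediate
11 | 4-(Dn)but-1-en-2-yl trifluoromethanesulfonate | C=C(OS(=O)(=O)C(F)(F)F)CC[C@@H]1C(C)=CC[C@@H]2C(C)(C)CCC[C@@]12C | intermediate
12 | acrolein diethyl acetal, 3,3-diethoxyprop-1-ene | C=CC(OCC)OCC | starting material
13 | 9-(3,3-diethoxypropyl)-9-borabicyclo[3.3.1]nonane | CCOC(CCB1C2CCCC1CCC2)OCC | intermediate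
14 | (1R,4aR,8aR)-1-(6,6-diethoxy-3-methylidenehexyl)-2,5,5,8a-tetramethyl-1,4,4a,5,6,7,8,8a-octahydronaphthalene | CCOC(CCC(=C)CC[C@@H]1C(C)=CC[C@@H]2C(C)(C)CCC[C@@]12C)OCC | intermediate
15 | 4-methylidene-6-(Dn)hexanal | O=CCCC(=C)CC[C@@H]1C(C)=CC[C@@H]2C(C)(C)CCC[C@@]12C | intermediate
16 | (4S)-4-benzyl-3-propanoyl-1,3-oxazolidin-2-one | CCC(=O)N1[C@@H](Cc2ccccc2)COC1=O | starting material
17 | dibutylboron Z-enolate of 16 | CCCCB(CCCC)O/C(=C\C)N1[C@@H](Cc2ccccc2)COC1=O | intermediate
18 | (4S)-4-benzyl-3-[(2S,3R)-3-hydroxy-2-methyl-6-methylidene-8-(Dn)octanoyl]-1,3-oxazolidin-2-one | O=C(N1[C@@H](Cc2ccccc2)COC1=O)[C@@H](C)[C@H](O)CCC(=C)CC[C@@H]3C(C)=CC[C@@H]4C(C)(C)CCC[C@@]34C | intermediate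
19 | (2R,3R)-2-methyl-6-methylidene-8-(Dn)octane-1,3-diol | OC[C@@H](C)[C@H](O)CCC(=C)CC[C@@H]1C(C)=CC[C@@H]2C(C)(C)CCC[C@@]12C | intermediate
20 | (2R,3R)-1-[(tert-butyldiphenylsilyl)oxy]-2-methyl-6-methylidene-8-(Dn)octan-3-ol | CC(C)(C)[Si](c1ccccc1)(c1ccccc1)OC[C@@H](C)[C@H](O)CCC(=C)CC[C@@H]2C(C)=CC[C@@H]3C(C)(C)CCC[C@@]23C | intermediate
21 | (2R,3R)-1-[(tert-butyldiphenylsilyl)oxy]-2-methyl-6-methylidene-8-(Dn)octan-3-yl methanesulfonate | CC(C)(C)[Si](c1ccccc1)(c1ccccc1)OC[C@@H](C)[C@H](OS(C)(=O)=O)CCC(=C)CC[C@@H]2C(C)=CC[C@@H]3C(C)(C)CCC[C@@]23C | intermediate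
22 | (2R,3R,6RS)-1-[(tert-butyldiphenylsilyl)oxy]-2,6-dimethyl-8-(Dn)-6-[(triethylsilyl)peroxy]octan-3-yl methanesulfonate | CC(C)(C)[Si](c1ccccc1)(c1ccccc1)OC[C@@H](C)[C@H](OS(C)(=O)=O)CCC(C)(OO[Si](CC)(CC)CC)CC[C@@H]2C(C)=CC[C@@H]3C(C)(C)CCC[C@@]23C | intermediate
23 | tetrabutylammonium peroxide formed from 22 by loss of the triethylsilyl group | CC(C)(C)[Si](c1ccccc1)(c1ccccc1)OC[C@@H](C)[C@H](OS(C)(=O)=O)CCC(C)(O[O-])CC[C@@H]2C(C)=CC[C@@H]3C(C)(C)CCC[C@@]23C.CCCC[N+](CCCC)(CCCC)CCCC | intermediate
24 | tert-butyl{(2R)-2-[(3S,6S)-6-methyl-6-(2-(Dn)ethyl)-1,2-dioxan-3-yl]propoxy}diphenylsilane | CC(C)(C)[Si](c1ccccc1)(c1ccccc1)OC[C@@H](C)[C@@H]1CC[C@](C)(CC[C@@H]2C(C)=CC[C@@H]3C(C)(C)CCC[C@@]23C)OO1 | intermediate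
25 | (2R)-2-[(3S,6S)-6-methyl-6-(2-(Dn)ethyl)-1,2-dioxan-3-yl]propan-1-ol | OC[C@@H](C)[C@@H]1CC[C@](C)(CC[C@@H]2C(C)=CC[C@@H]3C(C)(C)CCC[C@@]23C)OO1 | intermediate
26 | (2S)-2-[(3S,6S)-6-methyl-6-(2-(Dn)ethyl)-1,2-dioxan-3-yl]propanal | O=C[C@@H](C)[C@@H]1CC[C@](C)(CC[C@@H]2C(C)=CC[C@@H]3C(C)(C)CCC[C@@]23C)OO1 | intermediate
27 | (2S)-2-[(3S,6S)-6-methyl-6-(2-(Dn)ethyl)-1,2-dioxan-3-yl]propanoic acid | OC(=O)[C@@H](C)[C@@H]1CC[C@](C)(CC[C@@H]2C(C)=CC[C@@H]3C(C)(C)CCC[C@@]23C)OO1 | intermediate
28 | methyl (2S)-2-[(3S,6S)-6-methyl-6-(2-(Dn)ethyl)-1,2-dioxan-3-yl]propanoate (CNP0124238.1) | COC(=O)[C@@H](C)[C@@H]1CC[C@](C)(CC[C@@H]2C(C)=CC[C@@H]3C(C)(C)CCC[C@@]23C)OO1 | target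

**Step count**
Total: 19 steps. Longest linear sequence: 19 steps (1 → 28); 12 and 16 are used as purchased.

**Steps most likely to fail, with fallbacks**

Step 15. Two things may go wrong: hydrogen-atom transfer to the ring C7=C8 alkene may compete with the side-chain alkene, and there is no facial control at C13. The fallback closes the ring from the other oxygen and sets out from mesylate 21. KOH and 50% H2O2 in MeOH/THF at 0 °C should displace the mesylate with inversion (SN2) to give the (3S)-hydroperoxide F1. Hg(OAc)2 in CH2Cl2 at room temperature should then close the dioxane by 6-exo cycloperoxymercuration of the methylidene group, through a chair transition state with the C3 substituent equatorial, to give the acetoxymercuriomethyl dioxane F2. NaBH4 in aqueous NaOH at 0 °C should replace mercury by hydrogen, and the route is rejoined at silyl ether 24 after removal of the C6 epimer.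

Step 16. The peroxide anion may act as a base and cause E2 elimination of the secondary mesylate, or fluoride may remove the silyl ether too early. The fallback uses a more reactive, unprotected electrophile and sets out from diol 19. 1,1'-Sulfonyldiimidazole and NaH in THF should give the six-membered cyclic sulfate F3. Co(thd)2, O2 and Et3SiH, as in step 15, should give the triethylsilyl peroxide F4. Bu4NF in THF should release the peroxide anion, which opens the cyclic sulfate at C3 with inversion (6-exo-tet) to the sulfate monoester F5. Catalytic H2SO4 and water in THF should hydrolyse this ester, and the route is rejoined at alcohol 25 after removal of the C6 epimer; steps 13, 14 and 17 are then not needed.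

Step 7. The hydrogen back-transfer may be poorly regioselective, with loss of the C9 hydrogen instead of a C7 hydrogen giving the tetrasubstituted alkene. The fallback fixes the alkene position through a ketone and sets out from ketone 8. 1,2-Bis(trimethylsilyloxy)ethane with catalytic Me3SiOTf in CH2Cl2 at −78 °C should protect the C13 ketone as the dioxolane F6. Ozonolysis (O3, CH2Cl2/MeOH, −78 °C; Me2S) should cleave C8=C17 to the C8 ketone F7. LiN(iPr)2 in THF at −78 °C, then PhNTf2, should deprotonate the less hindered C7 under kinetic control and give the C7-ene enol triflate F8. Me2CuLi in Et2O at −20 °C should replace the triflate by methyl to give the C7-ene dioxolane F9. Pyridinium p-toluenesulfonate in wet acetone should remove the ketal, and the route is rejoined at ketone 9.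

**Further compounds**
F1 | step 15 | tert-butyl{[(2R,3S)-3-hydroperoxy-2-methyl-6-methylidene-8-(Dn)octyl]oxy}diphenylsilane | CC(C)(C)[Si](c1ccccc1)(c1ccccc1)OC[C@@H](C)[C@@H](OO)CCC(=C)CC[C@@H]2C(C)=CC[C@@H]3C(C)(C)CCC[C@@]23C
F2 | step 15 | {[(3S,6S)-3-{(2R)-1-[(tert-butyldiphenylsilyl)oxy]propan-2-yl}-6-[2-(Dn)ethyl]-1,2-dioxan-6-yl]methyl}mercury acetate | CC(C)(C)[Si](c1ccccc1)(c1ccccc1)OC[C@@H](C)[C@@H]1CC[C@](C[Hg]OC(C)=O)(CC[C@@H]2C(C)=CC[C@@H]3C(C)(C)CCC[C@@]23C)OO1
F3 | step 16 | (4R,5R)-5-methyl-4-[3-methylidene-5-(Dn)pentyl]-1,3,2-dioxathiane 2,2-dioxide | O=S1(=O)OC[C@@H](C)[C@H](O1)CCC(=C)CC[C@@H]2C(C)=CC[C@@H]3C(C)(C)CCC[C@@]23C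
F4 | step 16 | (4R,5R)-5-methyl-4-{3-methyl-5-(Dn)-3-[(triethylsilyl)peroxy]pentyl}-1,3,2-dioxathiane 2,2-dioxide, both epimers at the peroxy carbon | O=S1(=O)OC[C@@H](C)[C@H](O1)CCC(C)(OO[Si](CC)(CC)CC)CC[C@@H]2C(C)=CC[C@@H]3C(C)(C)CCC[C@@]23C
F5 | step 16 | tetrabutylammonium (2R)-2-[(3S,6S)-6-methyl-6-(2-(Dn)ethyl)-1,2-dioxan-3-yl]propyl sulfate | [O-]S(=O)(=O)OC[C@@H](C)[C@@H]1CC[C@](C)(CC[C@@H]2C(C)=CC[C@@H]3C(C)(C)CCC[C@@]23C)OO1.CCCC[N+](CCCC)(CCCC)CCCC
F6 | step 7 | 2-methyl-2-[2-(Dx)ethyl]-1,3-dioxolane | CC1(CC[C@@H]2C(=C)CC[C@@H]3C(C)(C)CCC[C@@]23C)OCCO1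
F7 | step 7 | 13,13-(ethylenedioxy)-14,15,17-trinor-ent-labdan-8-one | CC1(CC[C@@H]2C(=O)CC[C@@H]3C(C)(C)CCC[C@@]23C)OCCO1
F8 | step 7 | 13,13-(ethylenedioxy)-14,15,17-trinor-ent-labd-7-en-8-yl trifluoromethanesulfonate | CC1(CC[C@@H]2C(OS(=O)(=O)C(F)(F)F)=CC[C@@H]3C(C)(C)CCC[C@@]23C)OCCO1
F9 | step 7 | 2-methyl-2-[2-(Dn)ethyl]-1,3-dioxolane | CC1(CC[C@@H]2C(C)=CC[C@@H]3C(C)(C)CCC[C@@]23C)OCCO1
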